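The target is (2S)-4'-O-geranylnaringenin. The flavanone is cut through ring C at O1–C2 and C3–C4. O1, C8a, C4a and C4 come from an ortho-quinone methide grown on the phloroglucinol ring A. C2 and C3 are the vinyl carbons of a 4-geranyloxystyrene that already carries ring B and the side chain. One chiral-acid-catalysed oxa-[4+2] cycloaddition closes ring C, forms both bonds and sets C2 (S). C4 arrives already oxygenated, as a methyl ether one oxidation level below the ketone. The precursors are a salicylaldehyde with one free ortho hydroxyl and two silylated phenols, activated in the flask by trimethyl orthoformate, and the styrene.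

Key step: step 3

Remark: flavonoid numbering is used for the chroman compounds (O1, C2, C3, C4, C4a, C5–C8, C8a; ring A = phloroglucinol ring, ring B = 4-oxyphenyl ring, ring C = pyran ring).

Assumption: which antipode of the acid catalyst gives the 2S series cannot be predicted with confidence. The acid enantiomer is chosen to deliver 2S, and a first run shows which one that is.

Step 1
Reactants: 1 2,4,6-trihydroxybenzaldehyde
Product: 2 2-hydroxy-4,6-bis(triisopropylsilyloxy)benzaldehyde
Conditions: TIPSCl (2.1 equiv), imidazole (4.5 equiv), DMF, 0 °C to rt
Reagents that add atoms: chlorotriisopropylsilane (TIPSCl), CC(C)[Si](Cl)(C(C)C)C(C)C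
Why: Phenol silylation with a chlorosilane and imidazole should stop at the bis-ether, because the para hydroxyl and one ortho hydroxyl react while the last ortho hydroxyl is tied up in a hydrogen bond to the formyl oxygen and is too unreactive toward the hindered chlorosilane, and the symmetry of 1 makes the two ortho positions equivalent.

Step 2
Reactants: 3 4-acetoxystyrene; 4 geranyl bromide
Product: 6 4-(geranyloxy)styrene, via potassium 4-vinylphenoxide 5 (not isolated)
Conditions: KOH (2.05 equiv), DMSO–H2O (20:1), rt; then 4 (1.1 equiv), 0 °C to rt
Reagents that add atoms: none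
Why: Hydroxide saponifies the aryl acetate and the phenoxide then undergoes Williamson etherification by SN2 attack on the primary allylic bromide in a dipolar aprotic medium that favours O- over C-alkylation, so the E alkene of the geranyl unit is carried over unchanged and no stereocentre is involved.

Step 3
Reactants: 2 2-hydroxy-4,6-bis(triisopropylsilyloxy)benzaldehyde; 6 4-(geranyloxy)styrene; 7 trimethyl orthoformate
Product: 10 (2S,4S)-4'-O-geranyl-4-methoxy-5,7-bis(triisopropylsilyloxy)flavan, via dimethyl acetal 8 (not isolated), via methoxy ortho-quinone methide 9 (not isolated)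
Conditions: 7 (1.5 equiv), 3,3'-bis(2,4,6-triisopropylphenyl)-1,1'-binaphthyl-2,2'-diyl N-triflylphosphoramide (5 mol %, the enantiomer that gives (2S,4S)-10), 5 Å MS, toluene, rt; then 6 (1.3 equiv, slow addition), −40 °C
Reagents that add atoms: none
Why: Proposed new method: the acid and orthoformate 7 convert 2 into acetal 8 and ionise it to the O-protonated form of methoxy ortho-quinone methide 9, an aryl oxocarbenium ion held in a contact ion pair by a hydrogen bond between its phenolic OH and the chiral phosphoramide anion; the terminal carbon of styrene 6 then bonds to the methide carbon (C3–C4) and the phenolic oxygen captures the developing 4-alkoxybenzylic carbon (O1–C2) in an asynchronous inverse-electron-demand oxa-Diels–Alder reaction. The closest known reaction types are the achiral Lewis-acid three-component coupling of salicylaldehydes, orthoformates and styrenes to 4-alkoxy-2-arylchromans and chiral Brønsted-acid [4+2] cycloadditions of ortho-quinone methides generated in the flask, including intramolecular cases that start from salicylaldehyde acetals. Ring C closes by this formal [4+2] cycloaddition, which in the stepwise limit is a six-membered collapse of the phenol oxygen onto the benzylic cation. C2 is set by the catalyst anion, which sits at the O1 terminus through the OH···anion hydrogen bond and shields one face of the styrene carbon as O1–C2 forms, while C4 follows from endo approach of the aryl group to the (E)-methoxy methide and should come out 2,4-cis. The step needs regioselectivity, secured by the 4-alkoxy group of 6, which polarises the alkene so that the aryl-bearing carbon becomes C2; it needs chemoselectivity for the styrene over the trisubstituted geranyl alkenes, secured by the far higher nucleophilicity of the 4-alkoxystyrene and an acid of only moderate strength; and it needs absolute control at C2 alone, since C4 is oxidised in step 5. The silyl cap on the second ortho oxygen keeps product 10 from forming a new quinone methide, and the two silyloxy donors stabilise 9 enough for ionisation at low temperature.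

Step 4
Reactants: 10 (2S,4S)-4'-O-geranyl-4-methoxy-5,7-bis(triisopropylsilyloxy)flavan
Product: 11 (2S)-4'-O-geranyl-5,7-bis(triisopropylsilyloxy)flavan-4-ol (both C4 epimers)
Conditions: PPTS (0.2 equiv), THF–H2O (4:1), rt to 40 °C
Reagents that add atoms: water, O
Why: In this acid-catalysed SN1 solvolysis the C4–OMe bond, flanked ortho and para by O1 and the two silyloxy groups of ring A, should ionise under mild acid and the cation be trapped by the large excess of water, while C2 lies outside the ionising bond and keeps its S configuration, the aryl silyl ethers and the allylic aryl ether tolerate pyridinium tosylate, and the new C4 centre is left uncontrolled because it is removed in step 5.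

Step 5
Reactants: 11 (2S)-4'-O-geranyl-5,7-bis(triisopropylsilyloxy)flavan-4-ol
Product: 12 (2S)-4'-O-geranyl-5,7-bis(triisopropylsilyloxy)flavanone
Conditions: Dess–Martin periodinane (1.3 equiv), pyridine (3 equiv), CH2Cl2, 0 °C to rt
Reagents that add atoms: none
Why: Dess–Martin oxidation of a secondary benzylic alcohol under pyridine buffering should convert both C4 epimers into the same ketone without touching the trisubstituted alkenes or the silyl ethers, and C2, which is beta to the new carbonyl, cannot epimerise by enolisation.

Step 6
Reactants: 12 (2S)-4'-O-geranyl-5,7-bis(triisopropylsilyloxy)flavanone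
Product: 13 (2S)-4'-O-geranylnaringenin (target)
Conditions: TBAF (2.5 equiv), AcOH (3 equiv), THF, 0 °C
Reagents that add atoms: none
Why: Fluoride-induced cleavage of the two aryl silyl ethers is fast, and acetic acid protonates each phenoxide as it forms, so that the base-triggered retro-oxa-Michael opening to the 2'-hydroxychalcone, the only pathway that would racemise C2, should be suppressed, while the geranyl ether is inert to fluoride.

Compound list
1 | 2,4,6-trihydroxybenzaldehyde | O=Cc1c(O)cc(O)cc1O | starting material
2 | 2-hydroxy-4,6-bis(triisopropylsilyloxy)benzaldehyde | O=Cc1c(O)cc(O[Si](C(C)C)(C(C)C)C(C)C)cc1O[Si](C(C)C)(C(C)C)C(C)C | intermediate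
3 | 4-acetoxystyrene (4-ethenylphenyl acetate) | CC(=O)Oc1ccc(C=C)cc1 | starting material
4 | geranyl bromide ((2E)-1-bromo-3,7-dimethylocta-2,6-diene) | CC(C)=CCC/C(C)=C/CBr | starting material
5 | potassium 4-vinylphenoxide (formed in the flask, not isolated) | [K+].[O-]c1ccc(C=C)cc1 | intermediate
6 | 4-(geranyloxy)styrene (1-ethenyl-4-{[(2E)-3,7-dimethylocta-2,6-dien-1-yl]oxy}benzene) | CC(C)=CCC/C(C)=C/COc1ccc(C=C)cc1 | intermediate
7 | trimethyl orthoformate | COC(OC)OC | starting material
8 | 2-(dimethoxymethyl)-3,5-bis(triisopropylsilyloxy)phenol, the dimethyl acetal of 2 (formed in the flask, not isolated) | COC(OC)c1c(O)cc(O[Si](C(C)C)(C(C)C)C(C)C)cc1O[Si](C(C)C)(C(C)C)C(C)C | intermediate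
9 | (6E)-6-(methoxymethylidene)-3,5-bis(triisopropylsilyloxy)cyclohexa-2,4-dien-1-one, the methoxy ortho-quinone methide, which reacts as its O-protonated ion pair with the catalyst anion (not isolated) | CO/C=C1/C(=O)C=C(O[Si](C(C)C)(C(C)C)C(C)C)C=C1O[Si](C(C)C)(C(C)C)C(C)C | intermediate
10 | (2S,4S)-2-{4-[(2E)-3,7-dimethylocta-2,6-dien-1-yloxy]phenyl}-4-methoxy-5,7-bis(triisopropylsilyloxy)chromane (2,4-cis) | CC(C)=CCC/C(C)=C/COc1ccc([C@@H]2C[C@H](OC)c3c(O[Si](C(C)C)(C(C)C)C(C)C)cc(O[Si](C(C)C)(C(C)C)C(C)C)cc3O2)cc1 | intermediate
11 | (2S)-2-{4-[(2E)-3,7-dimethylocta-2,6-dien-1-yloxy]phenyl}-5,7-bis(triisopropylsilyloxy)chroman-4-ol, mixture of C4 epimers (C4 left undefined on purpose) | CC(C)=CCC/C(C)=C/COc1ccc([C@@H]2CC(O)c3c(O[Si](C(C)C)(C(C)C)C(C)C)cc(O[Si](C(C)C)(C(C)C)C(C)C)cc3O2)cc1 | intermediate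
12 | (2S)-2-{4-[(2E)-3,7-dimethylocta-2,6-dien-1-yloxy]phenyl}-5,7-bis(triisopropylsilyloxy)chroman-4-one | CC(C)=CCC/C(C)=C/COc1ccc([C@@H]2CC(=O)c3c(O[Si](C(C)C)(C(C)C)C(C)C)cc(O[Si](C(C)C)(C(C)C)C(C)C)cc3O2)cc1 | intermediate
13 | (2S)-2-{4-[(2E)-3,7-dimethylocta-2,6-dien-1-yloxy]phenyl}-5,7-dihydroxychroman-4-one (4'-O-geranylnaringenin) | CC(C)=CCC/C(C)=C/COc1ccc([C@@H]2CC(=O)c3c(O)cc(O)cc3O2)cc1 | target

Total step count: 6. Longest linear sequence: 5 steps (step 1 or step 2, then steps 3, 4, 5 and 6).

Steps most likely to fail

Step 3. What may go wrong: poor facial discrimination at C2, because the styrene offers the catalyst anion no binding site; acid-induced oligomerisation of 6; or erosion of C2 through reversible ionisation of the O1–C2 bond. The fallback uses known chemistry and replaces asymmetric induction by racemic assembly followed by kinetic resolution. It sets out from 2, 6 and 7, which are combined under Sc(OTf)3 catalysis (CH2Cl2, 0 °C) in the established Lewis-acid three-component coupling to give racemic 4'-O-geranyl-4-methoxy-5,7-bis(triisopropylsilyloxy)flavan F1. Hydrolysis as in step 4 should give racemic 4'-O-geranyl-5,7-bis(triisopropylsilyloxy)flavan-4-ol F2, and Dess–Martin oxidation as in step 5 should give racemic 4'-O-geranyl-5,7-bis(triisopropylsilyloxy)flavanone F3. Kinetic resolution by asymmetric transfer hydrogenation with RuCl(p-cymene)[(R,R)-TsDPEN] and HCO2H/Et3N, stopped near half conversion, should reduce the 2R ketone from the face remote from its 2-aryl group to the cis alcohol (2R,4R)-4'-O-geranyl-5,7-bis(triisopropylsilyloxy)flavan-4-ol F4. The 2S ketone should be left behind and is separated by chromatography; it is compound 12, where the route is rejoined. The sense of the resolution follows the usual model for aryl ketones and is to be confirmed; otherwise the other catalyst antipode is used.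

Step 4. What may go wrong: the C4 cation eliminates to the flav-3-ene or alkylates a second electron-rich ring instead of being trapped by water, or the acid attacks the allylic aryl ether. The fallback unmasks C4 oxidatively instead of hydrolytically. It sets out from 10: DDQ in CH2Cl2–pH 7 buffer at 0 °C abstracts the C4 hydride, which is activated by the methoxy group and ring A, water adds to the oxocarbenium ion and the hemiketal loses methanol. This is the known oxidative cleavage of electron-rich benzylic methyl ethers to carbonyl compounds. It bypasses 11 and comes back to the route at 12 with no new compound on the way (F0).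

Step 2. What may go wrong: the vinylphenoxide set free in the pot oligomerises or is C-allylated, or hydroxide consumes 4. The fallback builds the vinyl group after the ether. It sets out from 4: Williamson etherification of commercial 4-hydroxybenzaldehyde (K2CO3, DMF, rt) should give 4-(geranyloxy)benzaldehyde F5, and Wittig methylenation (Ph3PCH3Br, KOt-Bu, THF, 0 °C) returns to the route at 6.

Further compounds
F1 | step 3 | racemic 4'-O-geranyl-4-methoxy-5,7-bis(triisopropylsilyloxy)flavan (racemate, stereocentres left unspecified) | CC(C)=CCC/C(C)=C/COc1ccc(C2CC(OC)c3c(O[Si](C(C)C)(C(C)C)C(C)C)cc(O[Si](C(C)C)(C(C)C)C(C)C)cc3O2)cc1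
F2 | step 3 | racemic 4'-O-geranyl-5,7-bis(triisopropylsilyloxy)flavan-4-ol (racemate, stereocentres left unspecified) | CC(C)=CCC/C(C)=C/COc1ccc(C2CC(O)c3c(O[Si](C(C)C)(C(C)C)C(C)C)cc(O[Si](C(C)C)(C(C)C)C(C)C)cc3O2)cc1
F3 | step 3 | racemic 4'-O-geranyl-5,7-bis(triisopropylsilyloxy)flavanone (racemate, C2 left unspecified) | CC(C)=CCC/C(C)=C/COc1ccc(C2CC(=O)c3c(O[Si](C(C)C)(C(C)C)C(C)C)cc(O[Si](C(C)C)(C(C)C)C(C)C)cc3O2)cc1
F4 | step 3 | (2R,4R)-4'-O-geranyl-5,7-bis(triisopropylsilyloxy)flavan-4-ol (2,4-cis) | CC(C)=CCC/C(C)=C/COc1ccc([C@H]2C[C@@H](O)c3c(O[Si](C(C)C)(C(C)C)C(C)C)cc(O[Si](C(C)C)(C(C)C)C(C)C)cc3O2)cc1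
F0 | step 4 | none | none
F5 | step 2 | 4-(geranyloxy)benzaldehyde | CC(C)=CCC/C(C)=C/COc1ccc(C=O)cc1
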